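**Strategy.** The route rests on the C5–C7 bond that joins the oxane CH to the exocyclic C(Cl)Me carbon (ring O1, C2–C6; side chain C7–C8=C9Br). It is forged by an Ireland–Claisen rearrangement whose migrating terminus is a chloroalkene carbon. In one operation an (R)-α-silyl (Z)-3-chloroallyl ester of (Z)-5-chlorohex-4-enoic acid trades its single C–Si stereocentre for the vicinal C5/C7 pair, creates the tertiary allylic chloride and leaves an (E)-vinylsilane as precursor of the (E)-bromoalkene. The second chloroalkene of that ester is a masked methyl ketone, on which NBS later closes the oxane and sets C3–Br and the C2 hemiketal.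

Key step: step 9

Remark: target locants (O1, C2 hemiketal carbon, C3 CHBr, C4, C5 ring CH, C6 OCH2, C7 CCl, C8=C9) are used for all intermediates; the sense of induction in step 6 is assigned by analogy with the transfer hydrogenation of ynones.

Step 1
Reactants: 1 but-2-yn-1-ol
Product: 2 (Z)-3-chlorobut-2-en-1-ol
Conditions: Red-Al, THF, 0 °C → rt; then NCS, −78 → 0 °C
Reagents that add atoms: N-chlorosuccinimide, O=C1CCC(=O)N1Cl
Why: Alkoxide-directed trans-hydroalumination of the propargylic alcohol places aluminium on C3 cis to the carbinol carbon in a five-membered alanate, and chlorodealumination with retention should give the Z chloroalkene (hydroalumination/halogenation of propargylic alcohols).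

Step 2
Reactants: 2 (Z)-3-chlorobut-2-en-1-ol; 3 diethyl malonate
Product: 5 diethyl 2-[(Z)-3-chlorobut-2-en-1-yl]malonate, via allylic mesylate 4 (not isolated)
Conditions: MsCl, Et3N, THF, −20 °C; then NaCH(CO2Et)2 (NaH, excess 3), THF, 0 °C → rt
Reagents that add atoms: none
Why: Malonic ester alkylation by SN2 at the primary allylic carbon of the mesylate, whose fully substituted γ-carbon disfavours SN2′, so the Z geometry is carried over and no stereocentre is formed.

Step 3
Reactants: 5 diethyl 2-[(Z)-3-chlorobut-2-en-1-yl]malonate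
Product: 7 (Z)-5-chlorohex-4-enoic acid, via malonic acid 6 (not isolated)
Conditions: KOH, EtOH–H2O, reflux; aq. HCl; then neat, 150 °C
Reagents that add atoms: potassium hydroxide, [K+].[OH-]
Why: Saponification and thermal decarboxylation of the malonic acid, conditions to which a vinyl chloride is inert (its hydrolysis needs concentrated acid).

Step 4
Reactants: 1 but-2-yn-1-ol
Product: 9 rac-1-(trimethylsilyl)but-2-yn-1-ol, via silyl ether 8 (not isolated)
Conditions: n-BuLi, THF, −78 °C; TMSCl, → 0 °C; then t-BuLi, −78 °C; AcOH, −78 °C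
Reagents that add atoms: chlorotrimethylsilane, C[Si](C)(C)Cl
Why: O-Silylation, then lithiation of the propargylic OCH2 and retro-[1,2]-Brook migration of silicon from O to C, driven by formation of the lithium alkoxide and frozen by the cold acidic quench; the product is racemic.

Step 5
Reactants: 9 rac-1-(trimethylsilyl)but-2-yn-1-ol
Product: 10 1-(trimethylsilyl)but-2-yn-1-one
Conditions: (COCl)2, DMSO, CH2Cl2, −78 °C; Et3N, −78 → −20 °C
Reagents that add atoms: none
Why: Swern oxidation of an α-silyl carbinol to the acylsilane, a cold, non-nucleophilic method that avoids Brook rearrangement and Si–C(=O) cleavage.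

Step 6
Reactants: 10 1-(trimethylsilyl)but-2-yn-1-one
Product: 11 (R)-1-(trimethylsilyl)but-2-yn-1-ol
Conditions: Ru[(R,R)-TsDPEN](p-cymene) (2 mol %), i-PrOH, rt
Reagents that add atoms: none
Why: Noyori asymmetric transfer hydrogenation of an alkynyl ketone under base-free conditions, in which the alkynyl group takes the π-site of the Ru–H/N–H transition state so that the catalyst sets the carbinol centre (R expected from the R,R antipode, to be confirmed before use), while the neutral medium spares the acylsilane.

Step 7
Reactants: 11 (R)-1-(trimethylsilyl)but-2-yn-1-ol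
Product: 12 (1R,2Z)-3-chloro-1-(trimethylsilyl)but-2-en-1-ol
Conditions: Red-Al, THF, −20 → 0 °C; then NCS, −78 → 0 °C
Reagents that add atoms: N-chlorosuccinimide, O=C1CCC(=O)N1Cl
Why: The same trans-hydroalumination/chlorodealumination as in step 1 should give the Z chloroalkene with chlorine cis to the carbinol carbon, the C–Si stereocentre is not involved, and the covalent aluminium alkoxide should not trigger Brook rearrangement at low temperature.

Step 8
Reactants: 7 (Z)-5-chlorohex-4-enoic acid; 12 (1R,2Z)-3-chloro-1-(trimethylsilyl)but-2-en-1-ol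
Product: 13 (1R,2Z)-3-chloro-1-(trimethylsilyl)but-2-en-1-yl (4Z)-5-chlorohex-4-enoate
Conditions: DCC, DMAP (cat.), CH2Cl2, 0 °C → rt
Reagents that add atoms: none
Why: Steglich esterification acylates oxygen under weakly basic conditions, so the C–Si stereocentre and both chloroalkenes are untouched.

Step 9
Reactants: 13 (1R,2Z)-3-chloro-1-(trimethylsilyl)but-2-en-1-yl (4Z)-5-chlorohex-4-enoate
Product: 16 (2R,3S,4E)-3-chloro-2-[(2Z)-3-chlorobut-2-en-1-yl]-3-methyl-5-(trimethylsilyl)pent-4-en-1-ol, via silyl ketene acetal 14 (not isolated), via silyl ester 15 (not isolated)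
Conditions: LDA, THF, −78 °C; TMSCl–Et3N, −78 °C → rt (40 °C if needed); then LiAlH4, −40 → 0 °C
Reagents that add atoms: none
Why: Proposed new method: an ester-enolate (Ireland–Claisen) [3,3] shift whose allyl terminus C7 carries chlorine has not been shown; the closest known reactions are the Ireland–Claisen rearrangements of α-silyl allylic esters (1,3-chirality transfer, (E)-vinylsilane product) and of 3,3-disubstituted or 3,3-difluoro allylic esters, and chlorine should be tolerated because the transition state places partial positive charge on the allyl fragment, which a chlorine lone pair supports, while formation of the silyl ester C=O drives the shift. LDA in THF without polar co-solvent should give the E(O)-enolate, trapped as (E)-silyl ketene acetal 14 (C4 chain cis to the allyloxy oxygen), which rearranges on warming through a chair; no ring is closed. SiMe3 on the carbinol carbon sits equatorial, because an axial silyl would be 1,3-diaxial to the Z chlorine, and this fixes which chair, and hence which face of each π system, is used and makes the new C8=C9 bond E. In that chair the C4 chain on C5 and the chlorine on C7 are both axial and the C7 methyl is equatorial, so the R carbinol centre is translated into 5R (through the enolate geometry) and 7S (through the Z chloroalkene geometry). The step needs E-selective enolisation and chair over boat, which the standard THF conditions and the acyclic substrate should secure. Silyl ester 15 is reduced in the same flask at low temperature so that the β-chloro carboxylate, which could lose CO2 and chloride, is never set free, and hydride should not attack the vinyl chlorides, the vinylsilane or the tertiary chloride under these conditions.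

Step 10
Reactants: 16 (2R,3S,4E)-3-chloro-2-[(2Z)-3-chlorobut-2-en-1-yl]-3-methyl-5-(trimethylsilyl)pent-4-en-1-ol
Product: 18 (2R,3S,5R)-3-bromo-5-[(2S,3E)-2-chloro-4-(trimethylsilyl)but-3-en-2-yl]-2-methyloxan-2-ol, via chloro ether 17 (not isolated)
Conditions: NBS (1.05 equiv), NaHCO3, CH2Cl2, −20 → 0 °C; then THF–H2O, 0 °C
Reagents that add atoms: N-bromosuccinimide, O=C1CCC(=O)N1Br; water, O
Why: Markovnikov bromoetherification of the chloroalkene, the intramolecular form of the NBS/water conversion of vinyl chlorides into α-bromo ketones: the hydroxyl attacks the chlorine-bearing C2 (6-endo-trig) anti to the bromonium on C3 through a chair with the C5 side chain equatorial, which places Br equatorial and cis to C5 (3S), the chloroalkene being more nucleophilic than the hindered, inductively deactivated vinylsilane, and hydrolysis of α-chloro ether 17 gives the hemiketal, which settles with OH axial and methyl equatorial (2R).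

Step 11
Reactants: 18 (2R,3S,5R)-3-bromo-5-[(2S,3E)-2-chloro-4-(trimethylsilyl)but-3-en-2-yl]-2-methyloxan-2-ol
Product: 19 (2R,3S,5R)-3-bromo-5-[(2S,3E)-4-bromo-2-chlorobut-3-en-2-yl]-2-methyloxan-2-ol (CNP0220042.1)
Conditions: NBS (1.2 equiv), MeCN, 0 °C → rt, dark
Reagents that add atoms: N-bromosuccinimide, O=C1CCC(=O)N1Br
Why: Electrophilic ipso-bromodesilylation of the vinylsilane: Br+ adds to the silicon-bearing C9, the β-silyl cation turns by the shorter path and loses silicon, so Br should replace Si with retention of the E geometry, and no other nucleophilic alkene remains and no stereocentre is touched.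

**Compound list**
1 | but-2-yn-1-ol | CC#CCO | starting material
2 | (Z)-3-chlorobut-2-en-1-ol | C/C(Cl)=C/CO | intermediate
3 | diethyl malonate | CCOC(=O)CC(=O)OCC | starting material
4 | (Z)-3-chlorobut-2-en-1-yl methanesulfonate | C/C(Cl)=C/COS(C)(=O)=O | intermediate
5 | diethyl 2-[(Z)-3-chlorobut-2-en-1-yl]malonate | CCOC(=O)C(C/C=C(/C)Cl)C(=O)OCC | intermediate
6 | 2-[(Z)-3-chlorobut-2-en-1-yl]malonic acid | OC(=O)C(C/C=C(/C)Cl)C(=O)O | intermediate
7 | (Z)-5-chlorohex-4-enoic acid | OC(=O)CC/C=C(/C)Cl | intermediate
8 | (but-2-yn-1-yloxy)trimethylsilane | CC#CCO[Si](C)(C)C | intermediate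
9 | rac-1-(trimethylsilyl)but-2-yn-1-ol | CC#CC(O)[Si](C)(C)C | intermediate
10 | 1-(trimethylsilyl)but-2-yn-1-one | CC#CC(=O)[Si](C)(C)C | intermediate
11 | (R)-1-(trimethylsilyl)but-2-yn-1-ol | CC#C[C@H](O)[Si](C)(C)C | intermediate
12 | (1R,2Z)-3-chloro-1-(trimethylsilyl)but-2-en-1-ol | C/C(Cl)=C/[C@H](O)[Si](C)(C)C | intermediate
13 | (1R,2Z)-3-chloro-1-(trimethylsilyl)but-2-en-1-yl (4Z)-5-chlorohex-4-enoate | C/C(Cl)=C/[C@H](OC(=O)CC/C=C(/C)Cl)[Si](C)(C)C | intermediate
14 | (E)-O-trimethylsilyl ketene acetal of 13 (C4 chain cis to the allyloxy oxygen) | C/C(Cl)=C/[C@H](O/C(O[Si](C)(C)C)=C\C/C=C(/C)Cl)[Si](C)(C)C | intermediate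
15 | trimethylsilyl (2R,3S,4E)-3-chloro-2-[(2Z)-3-chlorobut-2-en-1-yl]-3-methyl-5-(trimethylsilyl)pent-4-enoate | C[C@@](Cl)(/C=C/[Si](C)(C)C)[C@@H](C(=O)O[Si](C)(C)C)C/C=C(/C)Cl | intermediate
16 | (2R,3S,4E)-3-chloro-2-[(2Z)-3-chlorobut-2-en-1-yl]-3-methyl-5-(trimethylsilyl)pent-4-en-1-ol | C[C@@](Cl)(/C=C/[Si](C)(C)C)[C@@H](CO)C/C=C(/C)Cl | intermediate
17 | (2S,3S,5R)-3-bromo-2-chloro-5-[(2S,3E)-2-chloro-4-(trimethylsilyl)but-3-en-2-yl]-2-methyloxane | C[C@@](Cl)(/C=C/[Si](C)(C)C)[C@H]1CO[C@@](C)(Cl)[C@@H](Br)C1 | intermediate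
18 | (2R,3S,5R)-3-bromo-5-[(2S,3E)-2-chloro-4-(trimethylsilyl)but-3-en-2-yl]-2-methyloxan-2-ol | C[C@@](Cl)(/C=C/[Si](C)(C)C)[C@H]1CO[C@@](C)(O)[C@@H](Br)C1 | intermediate
19 | (2R,3S,5R)-3-bromo-5-[(2S,3E)-4-bromo-2-chlorobut-3-en-2-yl]-2-methyloxan-2-ol | C[C@@](Cl)(/C=C/Br)[C@H]1CO[C@@](C)(O)[C@@H](Br)C1 | target

**Step count.** Total: 11 steps. Longest linear sequence: 8 steps (steps 4–11 from but-2-yn-1-ol).

**Steps most likely to fail**

Step 9 (Proposed new method). The chloro-substituted terminus may not engage in the [3,3] shift before the enolate or ketene acetal decays to a ketene. Diastereoselectivity may also erode through a boat transition state or imperfect enolate geometry, and the tertiary allylic chloride may ionise on warming. The fallback uses known chemistry, sets out from acid 7 and comes back at alcohol 16. Acid 7 is joined to (R)-4-benzyloxazolidin-2-one (PivCl, Et3N; lithiated auxiliary) to give imide F1. Evans alkylation (NaHMDS, tert-butyl bromoacetate, −78 °C) sets C5 and gives alkylated imide F2. LiBH4 releases the auxiliary to give hydroxy ester F3, which closes under acid (TFA) to butyrolactone F4. Enolate methylation (LDA, MeI) gives trans-methyl lactone F5. A second enolisation and chlorination with NCS, anti to the C5 substituent, gives chloro lactone F6 with the C7 configuration of the target. DIBAL-H (−78 °C) gives lactol F7, and Takai olefination with Me3SiCHBr2/CrCl2 gives the (E)-vinylsilane alcohol 16.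

Step 10. NBS may attack the vinylsilane with 5-exo capture by the free hydroxyl, or the bromonium ion of the chloroalkene may be opened in the 5-exo (anti-Markovnikov) sense or without facial control. The fallback sets out from 16 and comes back at 19. Acetylation (Ac2O, pyridine) gives acetate F8, in which no oxygen can reach either alkene through a five- or six-membered ring. NBS (2.3 equiv) in MeCN–H2O then effects, in one flask, the oxidative hydrolysis of the chloroalkene by water (Br at C3, carbonyl at C2) and the bromodesilylation, giving bromo ketone acetate F9 as a mixture of C3 epimers. Acid-catalysed methanolysis of the acetate (HCl, MeOH) and aqueous work-up let the hydroxy ketone close to 19 and its C3 epimer, epi-hemiketal F10. The two are separated, and F10 is re-equilibrated through the ring-opened α-bromo ketone (LiBr, acetone) and recycled.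

Step 11. Ipso attack on a vinylsilane flanked by the quaternary C–Cl carbon may be slow, which would allow epimerisation at C3 through the ring-opened bromo ketone, over-bromination or partial loss of alkene geometry. The fallback sets out from 18 and comes back at 19. Ketalisation (MeOH, HC(OMe)3, PPTS) gives methyl ketal F11, which locks C3. Ozonolysis of its only alkene (O3, CH2Cl2–MeOH, −78 °C; Me2S) gives chloro aldehyde F12. Takai–Utimoto olefination (CHBr3, CrBr2, THF) gives (E)-bromoalkene ketal F13, and mild aqueous acid (PPTS, acetone–H2O) returns hemiketal 19.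

Further compounds
F1 | step 9 | (R)-4-benzyl-3-[(Z)-5-chlorohex-4-enoyl]oxazolidin-2-one | O=C1OC[C@@H](Cc2ccccc2)N1C(=O)CC/C=C(/C)Cl
F2 | step 9 | tert-butyl (3S,5Z)-3-{[(4R)-4-benzyl-2-oxooxazolidin-3-yl]carbonyl}-6-chlorohept-5-enoate | O=C1OC[C@@H](Cc2ccccc2)N1C(=O)[C@H](CC(=O)OC(C)(C)C)C/C=C(/C)Cl
F3 | step 9 | tert-butyl (3S,5Z)-6-chloro-3-(hydroxymethyl)hept-5-enoate | OC[C@H](CC(=O)OC(C)(C)C)C/C=C(/C)Cl
F4 | step 9 | (4S)-4-[(Z)-3-chlorobut-2-en-1-yl]oxolan-2-one | O=C1C[C@H](C/C=C(/C)Cl)CO1
F5 | step 9 | (3S,4S)-4-[(Z)-3-chlorobut-2-en-1-yl]-3-methyloxolan-2-one | C[C@@H]1C(=O)OC[C@H]1C/C=C(/C)Cl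
F6 | step 9 | (3S,4R)-3-chloro-4-[(Z)-3-chlorobut-2-en-1-yl]-3-methyloxolan-2-one | C[C@@]1(Cl)C(=O)OC[C@H]1C/C=C(/C)Cl
F7 | step 9 | (3S,4R)-3-chloro-4-[(Z)-3-chlorobut-2-en-1-yl]-3-methyloxolan-2-ol (anomers) | C[C@@]1(Cl)C(O)OC[C@H]1C/C=C(/C)Cl
F8 | step 10 | (2R,3S,4E)-3-chloro-2-[(2Z)-3-chlorobut-2-en-1-yl]-3-methyl-5-(trimethylsilyl)pent-4-en-1-yl acetate | C[C@@](Cl)(/C=C/[Si](C)(C)C)[C@@H](COC(C)=O)C/C=C(/C)Cl
F9 | step 10 | (2R,3S,4E)-5-bromo-2-(2-bromo-3-oxobutyl)-3-chloro-3-methylpent-4-en-1-yl acetate (both epimers at the CHBr carbon) | C[C@@](Cl)(/C=C/Br)[C@@H](COC(C)=O)CC(Br)C(C)=O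
F10 | step 10 | (2R,3R,5R)-3-bromo-5-[(2S,3E)-4-bromo-2-chlorobut-3-en-2-yl]-2-methyloxan-2-ol | C[C@@](Cl)(/C=C/Br)[C@H]1CO[C@@](C)(O)[C@H](Br)C1
F11 | step 11 | (2R,3S,5R)-3-bromo-5-[(2S,3E)-2-chloro-4-(trimethylsilyl)but-3-en-2-yl]-2-methoxy-2-methyloxane | C[C@@](Cl)(/C=C/[Si](C)(C)C)[C@H]1CO[C@@](C)(OC)[C@@H](Br)C1
F12 | step 11 | (2S)-2-[(3R,5S,6R)-5-bromo-6-methoxy-6-methyloxan-3-yl]-2-chloropropanal | C[C@@](Cl)(C=O)[C@H]1CO[C@@](C)(OC)[C@@H](Br)C1
F13 | step 11 | (2R,3S,5R)-3-bromo-5-[(2S,3E)-4-bromo-2-chlorobut-3-en-2-yl]-2-methoxy-2-methyloxane | C[C@@](Cl)(/C=C/Br)[C@H]1CO[C@@](C)(OC)[C@@H](Br)C1
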